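**Retrosynthetic overview**

1. The dihydropyran ring on ring B (O4'–CMe2–CH2–CH2–C3'–C4') is closed last, in a one-pot cascade on an unprotected isomer of the target, the 7-O-prenyl / 4'-O-(1,1-dimethylallyl) flavonol: [3,3] shift O4'→C3', [3,3] shift O7→C8, then 6-endo hydroalkoxylation.
2. Enabling feature: C3' lies ortho to O4' (ring B) and C8 lies ortho to O7 (ring A), so O4'–C4'=C3' and O7–C7=C8 are the vinyl-ether halves of two aromatic Claisen systems. The gem-dimethyl carbon of the pyran sits on O4', so the prenyl alkene delivered to C3' is within reach of O4'–H.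
3. The cascade precursor comes from a 5-O-MOM flavonol that still carries the robust 1,1-dimethylpropargyl ether (MOM cleavage, then Lindlar reduction). The pyranone ring C is made by Algar–Flynn–Oyamada cyclisation of a chalcone.
4. The chalcone comes from Claisen–Schmidt union of an A-ring ketone (from 2',4',6'-trihydroxyacetophenone) and a B-ring aldehyde (from 6-bromoveratraldehyde by demethylation, Stille prenylation and propargylation).
5. Ring order: benzene rings A and B are purchased; pyranone ring C is formed in step 7; the dihydropyran ring is formed in step 10.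

Key step: step 10

Remark on the chemistry: the target has no stereocentre, and the aryl–chromone axis is assumed to rotate freely, so the molecule is achiral and no stereocontrol is required. Flavone numbering is used throughout (ring B primed; the pyran oxygen is O4').

**Step 1**
Reactants: 1 2-bromo-4,5-dimethoxybenzaldehyde (6-bromoveratraldehyde)
Product: 2 2-bromo-4,5-dihydroxybenzaldehyde
Conditions: BBr3 (3 equiv), CH2Cl2, −78 °C to rt; then H2O
Reagents that add atoms: none
Why: Lewis-acid demethylation of aryl methyl ethers with BBr3 tolerates the aldehyde and aryl bromide, and is placed first because no alkene is present yet.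

**Step 2**
Reactants: 2 2-bromo-4,5-dihydroxybenzaldehyde
Product: 3 4,5-dihydroxy-2-(3-methylbut-2-en-1-yl)benzaldehyde
Conditions: tributyl(prenyl)stannane (1.3 equiv), Pd(PPh3)4 (5 mol%), DMF, 95 °C, Ar
Reagents that add atoms: tributyl(3-methylbut-2-en-1-yl)stannane, CCCC[Sn](CCCC)(CCCC)CC=C(C)C
Why: Stille cross-coupling of an ortho-formyl aryl bromide runs under neutral conditions that tolerate the free catechol, and reductive elimination at the unsubstituted allyl terminus should give the linear prenyl arene.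

**Step 3**
Reactants: 3 4,5-dihydroxy-2-(3-methylbut-2-en-1-yl)benzaldehyde
Product: 4 5-hydroxy-4-[(2-methylbut-3-yn-2-yl)oxy]-2-(3-methylbut-2-en-1-yl)benzaldehyde
Conditions: 3-chloro-3-methylbut-1-yne (1.2 equiv), DBU (1.1 equiv), CuCl2·2H2O (1 mol%), MeCN, 0 °C, N2
Reagents that add atoms: 3-chloro-3-methylbut-1-yne, C#CC(C)(C)Cl
Why: Copper-catalysed propargylic etherification of a phenol with a tertiary propargyl chloride should occur only at the 4-hydroxyl, which is para to the formyl group and clearly the more acidic, so one equivalent of base generates only that phenoxide.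

**Step 4**
Reactants: 5 1-(2,4,6-trihydroxyphenyl)ethanone (2',4',6'-trihydroxyacetophenone)
Product: 6 1-{2,6-dihydroxy-4-[(3-methylbut-2-en-1-yl)oxy]phenyl}ethanone
Conditions: prenyl bromide (1.0 equiv), K2CO3 (1.0 equiv), acetone, 50 °C
Reagents that add atoms: 1-bromo-3-methylbut-2-ene, CC(C)=CCBr
Why: Williamson etherification is selective for the 4-hydroxyl because the 2- and 6-hydroxyls are hydrogen-bonded to the ketone and less acidic.

**Step 5**
Reactants: 6 1-{2,6-dihydroxy-4-[(3-methylbut-2-en-1-yl)oxy]phenyl}ethanone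
Product: 7 1-{2-hydroxy-6-(methoxymethoxy)-4-[(3-methylbut-2-en-1-yl)oxy]phenyl}ethanone
Conditions: MOMCl (1.1 equiv), iPr2NEt (1.5 equiv), CH2Cl2, 0 °C to rt
Reagents that add atoms: chloromethyl methyl ether, COCCl
Why: MOM protection caps one of the two equivalent hydroxyls, after which the remaining hydroxyl is locked in a strong hydrogen bond to the carbonyl and should resist a second alkylation.

**Step 6**
Reactants: 7 1-{2-hydroxy-6-(methoxymethoxy)-4-[(3-methylbut-2-en-1-yl)oxy]phenyl}ethanone; 4 5-hydroxy-4-[(2-methylbut-3-yn-2-yl)oxy]-2-(3-methylbut-2-en-1-yl)benzaldehyde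
Product: 8 (2E)-1-{2-hydroxy-6-(methoxymethoxy)-4-[(3-methylbut-2-en-1-yl)oxy]phenyl}-3-{5-hydroxy-4-[(2-methylbut-3-yn-2-yl)oxy]-2-(3-methylbut-2-en-1-yl)phenyl}prop-2-en-1-one
Conditions: KOH (50% aq, excess), EtOH, rt, 36 h; then AcOH to pH 6
Reagents that add atoms: none
Why: Claisen–Schmidt aldol condensation with E1cB dehydration should give the conjugated (E)-enone as the thermodynamic alkene, and the MOM acetal, both ethers and the alkyne are inert to hydroxide at room temperature.

**Step 7**
Reactants: 8 the (E)-chalcone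
Product: 9 3-hydroxy-2-{5-hydroxy-4-[(2-methylbut-3-yn-2-yl)oxy]-2-(3-methylbut-2-en-1-yl)phenyl}-5-(methoxymethoxy)-7-[(3-methylbut-2-en-1-yl)oxy]-4H-chromen-4-one
Conditions: 30% H2O2 (excess), NaOH (2 M aq), MeOH–THF, 0 °C to rt
Reagents that add atoms: hydrogen peroxide, OO
Why: Algar–Flynn–Oyamada oxidative cyclisation of the 2'-hydroxychalcone should form the pyranone ring C and the 3-hydroxyl in one step, and the nucleophilic oxidant does not epoxidise the isolated prenyl alkenes or attack the alkyne.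

**Step 8**
Reactants: 9 the 5-O-MOM flavonol
Product: 10 3,5-dihydroxy-2-{5-hydroxy-4-[(2-methylbut-3-yn-2-yl)oxy]-2-(3-methylbut-2-en-1-yl)phenyl}-7-[(3-methylbut-2-en-1-yl)oxy]-4H-chromen-4-one
Conditions: HCl (0.5 M) in MeOH–THF, 0 °C to rt, short reaction time; NaHCO3 quench
Reagents that add atoms: none
Why: Acid-catalysed acetal exchange should remove the MOM group under very mild conditions, because the 5-O-MOM ether peri to the C4 carbonyl is unusually labile (cleavage gives the chelated 5-hydroxyl), so the aryl prenyl ether and the tertiary propargyl ether should survive.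

**Step 9**
Reactants: 10 the 5-hydroxy propargyl ether flavonol
Product: 11 3,5-dihydroxy-2-{5-hydroxy-4-[(2-methylbut-3-en-2-yl)oxy]-2-(3-methylbut-2-en-1-yl)phenyl}-7-[(3-methylbut-2-en-1-yl)oxy]-4H-chromen-4-one
Conditions: H2 (1 atm), Lindlar catalyst, quinoline, EtOAc, rt, monitored
Reagents that add atoms: none
Why: Lindlar semi-hydrogenation should reduce only the terminal alkyne to the vinyl group, leaving the trisubstituted prenyl alkenes and the chromone C2=C3 bond untouched; the alkyne is kept until this point because the resulting aryl 1,1-dimethylallyl ether is heat- and acid-sensitive.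

**Step 10**
Reactants: 11 the 7-O-prenyl / 4'-O-(1,1-dimethylallyl) flavonol
Product: 14 broussoflavonol E, via 2',3'-diprenylcatechol 7-prenyl ether 12 (not isolated), via 8-(1,1-dimethylallyl)-2',3'-diprenylcatechol 13 (not isolated)
Conditions: 1,2-dichlorobenzene (degassed, Ar), 120 °C, then 185 °C; cool to 40 °C, Amberlyst-15 (dry), same flask
Reagents that add atoms: none
Why: At 120 °C the ring-B 1,1-dimethylallyl ether should undergo a chair [3,3] shift from O4' to C3' through a dearomatised cyclohexadienone that re-aromatises to catechol 12, at 185 °C the 7-O-prenyl ether should shift likewise from O7 to C8 to give 13, and Amberlyst-15 then protonates the 3'-prenyl alkene so that O4' traps the tertiary cation. The closest known reaction types are the Claisen rearrangement of aryl 1,1-dimethylallyl ethers to ortho-prenylphenols, the Claisen rearrangement of 7-prenyloxy-5-hydroxyflavones to 8-(1,1-dimethylallyl)flavones, and the acid-catalysed cyclisation of ortho-prenylphenols to 2,2-dimethylchromans. The dihydropyran ring closes by a 6-endo-trig Markovnikov hydroalkoxylation, O4' bonding to the gem-dimethyl carbon. No stereocentre is formed, because the sp3 carbons of the dienone intermediates are erased on tautomerisation and both new quaternary carbons carry two identical methyl groups. The step needs C3' over C5' in ring B (C5' bears oxygen, so attack there is reversible and cannot tautomerise), C8 over C6 in ring A (the angular preference of 7-allyloxy-5-hydroxychromones, attributed to C7–C8 bond fixation in the chelated chromone), and closure at only one of three alkenes (the 2'-prenyl group has no ortho hydroxyl, and the vinyl group at C8 would have to give a secondary cation). The acid is added only after the 7-O-prenyl ether has rearranged, because that ether would otherwise be cleaved.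

**Compound list**

1 | 2-bromo-4,5-dimethoxybenzaldehyde | O=Cc1cc(OC)c(OC)cc1Br | starting material
2 | 2-bromo-4,5-dihydroxybenzaldehyde | O=Cc1cc(O)c(O)cc1Br | intermediate
3 | 4,5-dihydroxy-2-(3-methylbut-2-en-1-yl)benzaldehyde | O=Cc1cc(O)c(O)cc1CC=C(C)C | intermediate
4 | 5-hydroxy-4-[(2-methylbut-3-yn-2-yl)oxy]-2-(3-methylbut-2-en-1-yl)benzaldehyde | O=Cc1cc(O)c(OC(C)(C)C#C)cc1CC=C(C)C | intermediate
5 | 1-(2,4,6-trihydroxyphenyl)ethanone | CC(=O)c1c(O)cc(O)cc1O | starting material
6 | 1-{2,6-dihydroxy-4-[(3-methylbut-2-en-1-yl)oxy]phenyl}ethanone | CC(=O)c1c(O)cc(OCC=C(C)C)cc1O | intermediate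
7 | 1-{2-hydroxy-6-(methoxymethoxy)-4-[(3-methylbut-2-en-1-yl)oxy]phenyl}ethanone | CC(=O)c1c(O)cc(OCC=C(C)C)cc1OCOC | intermediate
8 | (2E)-chalcone from 7 and 4 | COCOc1cc(OCC=C(C)C)cc(O)c1C(=O)/C=C/c1cc(O)c(OC(C)(C)C#C)cc1CC=C(C)C | intermediate
9 | 3-hydroxy-5-(methoxymethoxy)-7-prenyloxy flavone with 2'-prenyl, 4'-O-(1,1-dimethylpropargyl), 5'-hydroxy ring B (achiral) | COCOc1cc(OCC=C(C)C)cc2oc(-c3cc(O)c(OC(C)(C)C#C)cc3CC=C(C)C)c(O)c(=O)c12 | intermediate
10 | 3,5-dihydroxy-7-prenyloxy flavone with 2'-prenyl, 4'-O-(1,1-dimethylpropargyl), 5'-hydroxy ring B (achiral) | Oc1cc(OCC=C(C)C)cc2oc(-c3cc(O)c(OC(C)(C)C#C)cc3CC=C(C)C)c(O)c(=O)c12 | intermediate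
11 | 3,5-dihydroxy-7-prenyloxy flavone with 2'-prenyl, 4'-O-(1,1-dimethylallyl), 5'-hydroxy ring B (achiral) | Oc1cc(OCC=C(C)C)cc2oc(-c3cc(O)c(OC(C)(C)C=C)cc3CC=C(C)C)c(O)c(=O)c12 | intermediate
12 | 2-[4,5-dihydroxy-2,3-bis(3-methylbut-2-en-1-yl)phenyl]-3,5-dihydroxy-7-[(3-methylbut-2-en-1-yl)oxy]-4H-chromen-4-one | Oc1cc(OCC=C(C)C)cc2oc(-c3cc(O)c(O)c(CC=C(C)C)c3CC=C(C)C)c(O)c(=O)c12 | intermediate (not isolated)
13 | 2-[4,5-dihydroxy-2,3-bis(3-methylbut-2-en-1-yl)phenyl]-3,5,7-trihydroxy-8-(2-methylbut-3-en-2-yl)-4H-chromen-4-one | C=CC(C)(C)c1c(O)cc(O)c2c(=O)c(O)c(-c3cc(O)c(O)c(CC=C(C)C)c3CC=C(C)C)oc12 | intermediate (not isolated)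
14 | broussoflavonol E, 3,5,7-trihydroxy-2-[8-hydroxy-2,2-dimethyl-5-(3-methylbut-2-en-1-yl)-3,4-dihydro-2H-chromen-6-yl]-8-(2-methylbut-3-en-2-yl)-4H-chromen-4-one (achiral) | C=CC(C)(C)c1c(O)cc(O)c2c(=O)c(O)c(-c3cc(O)c4c(c3CC=C(C)C)CCC(C)(C)O4)oc12 | target

**Step count and risks**

Total steps: 10 (steps 1–3 for the aldehyde, steps 4–5 for the ketone, steps 6–10 after union). Longest linear sequence: 8 steps (1, 2, 3, 6, 7, 8, 9, 10).

Steps most likely to fail:

1. Step 10. The ring-A shift may partly go to C6 instead of C8. At 185 °C the tertiary ether may fragment with loss of isoprene, or the new C8 side chain may cyclise onto O7. In the acid stage, protonation may not be confined to the 3'-prenyl alkene. The fallback moves the ring-A rearrangement to the symmetrical ketone, where both ortho positions are equivalent. It sets out from 6: Claisen rearrangement in N,N-diethylaniline at 190 °C should give 1-[2,4,6-trihydroxy-3-(2-methylbut-3-en-2-yl)phenyl]ethanone F1. Bis-MOM protection of the 4- and 6-hydroxyls (the hindered, chelated 2-hydroxyl stays free) gives 1-[2-hydroxy-4,6-bis(methoxymethoxy)-3-(2-methylbut-3-en-2-yl)phenyl]ethanone F2. Claisen–Schmidt condensation with 4 gives the (E)-chalcone F3, and Algar–Flynn–Oyamada cyclisation gives the 5,7-bis-MOM 8-(1,1-dimethylallyl) flavonol F4. HCl in MeOH gives the tetrahydroxy propargyl ether F5, and Lindlar reduction gives the 4'-O-(1,1-dimethylallyl) ether F6. F6 then needs only the mild ring-B Claisen shift (toluene, 110 °C), which returns to the route at 13, and Amberlyst-15 closes the ring to 14.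

2. Step 7. The phenoxide may attack the α-carbon (5-exo) and divert material to an aurone, a risk raised by the 6'-alkoxy group and the ortho-substituted ring B. The fallback fixes the ring size by acid-mediated benzylic opening of an isolated epoxide. It sets out from 8: MOMCl/NaH gives the tris-MOM (E)-chalcone F7. Weitz–Scheffer epoxidation (H2O2, NaOH) gives the racemic trans-epoxide F8. Dilute HCl in MeOH removes the MOM groups, and the freed 2'-hydroxyl opens the epoxide at the benzylic carbon (6-endo) to give the racemic trans-dihydroflavonol F9. Cold alkaline H2O2 dehydrogenates F9 to the flavonol, returning to the route at 10.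

3. Step 3. Site selectivity between the two catechol hydroxyls may be lost under the copper/DBU conditions, giving 5-O- or bis-ether, or the catechol may be oxidised. The fallback differentiates the hydroxyls with a precedented weak-base alkylation. It sets out from 3: allyl bromide/NaHCO3/NaI in DMF gives 4-(allyloxy)-5-hydroxy-2-(3-methylbut-2-en-1-yl)benzaldehyde F10. MOMCl/iPr2NEt gives 4-(allyloxy)-5-(methoxymethoxy)-2-(3-methylbut-2-en-1-yl)benzaldehyde F11. Pd(PPh3)4/morpholine removes the allyl group to give 4-hydroxy-5-(methoxymethoxy)-2-(3-methylbut-2-en-1-yl)benzaldehyde F12. Propargylation of the only free hydroxyl gives 5-(methoxymethoxy)-4-[(2-methylbut-3-yn-2-yl)oxy]-2-(3-methylbut-2-en-1-yl)benzaldehyde F13, and mild HCl/MeOH returns to the route at 4.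

**Further compounds**

F1 | step 10 | 1-[2,4,6-trihydroxy-3-(2-methylbut-3-en-2-yl)phenyl]ethanone | CC(=O)c1c(O)cc(O)c(C(C)(C)C=C)c1O
F2 | step 10 | 1-[2-hydroxy-4,6-bis(methoxymethoxy)-3-(2-methylbut-3-en-2-yl)phenyl]ethanone | CC(=O)c1c(OCOC)cc(OCOC)c(C(C)(C)C=C)c1O
F3 | step 10 | (E)-chalcone from F2 and 4 | COCOc1cc(OCOC)c(C(C)(C)C=C)c(O)c1C(=O)/C=C/c1cc(O)c(OC(C)(C)C#C)cc1CC=C(C)C
F4 | step 10 | 3-hydroxy-5,7-bis(methoxymethoxy)-8-(2-methylbut-3-en-2-yl) flavone with 2'-prenyl, 4'-O-(1,1-dimethylpropargyl), 5'-hydroxy ring B | C=CC(C)(C)c1c(OCOC)cc(OCOC)c2c(=O)c(O)c(-c3cc(O)c(OC(C)(C)C#C)cc3CC=C(C)C)oc12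
F5 | step 10 | 3,5,7-trihydroxy-8-(2-methylbut-3-en-2-yl) flavone with 2'-prenyl, 4'-O-(1,1-dimethylpropargyl), 5'-hydroxy ring B | C=CC(C)(C)c1c(O)cc(O)c2c(=O)c(O)c(-c3cc(O)c(OC(C)(C)C#C)cc3CC=C(C)C)oc12
F6 | step 10 | 3,5,7-trihydroxy-8-(2-methylbut-3-en-2-yl) flavone with 2'-prenyl, 4'-O-(1,1-dimethylallyl), 5'-hydroxy ring B | C=CC(C)(C)c1c(O)cc(O)c2c(=O)c(O)c(-c3cc(O)c(OC(C)(C)C=C)cc3CC=C(C)C)oc12
F7 | step 7 | tris-MOM (E)-chalcone from 8 | COCOc1cc(OCC=C(C)C)cc(OCOC)c1C(=O)/C=C/c1cc(OCOC)c(OC(C)(C)C#C)cc1CC=C(C)C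
F8 | step 7 | trans-epoxide of F7 (racemic, one enantiomer drawn) | COCOc1cc(OCC=C(C)C)cc(OCOC)c1C(=O)[C@H]1O[C@@H]1c1cc(OCOC)c(OC(C)(C)C#C)cc1CC=C(C)C
F9 | step 7 | trans-3,5-dihydroxy-7-prenyloxy flavanone with 2'-prenyl, 4'-O-(1,1-dimethylpropargyl), 5'-hydroxy ring B (racemic, one enantiomer drawn) | CC(C)=CCc1cc(OC(C)(C)C#C)c(O)cc1[C@@H]1[C@@H](O)C(=O)c2c(O)cc(OCC=C(C)C)cc2O1
F10 | step 3 | 4-(allyloxy)-5-hydroxy-2-(3-methylbut-2-en-1-yl)benzaldehyde | O=Cc1cc(O)c(OCC=C)cc1CC=C(C)C
F11 | step 3 | 4-(allyloxy)-5-(methoxymethoxy)-2-(3-methylbut-2-en-1-yl)benzaldehyde | O=Cc1cc(OCOC)c(OCC=C)cc1CC=C(C)C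
F12 | step 3 | 4-hydroxy-5-(methoxymethoxy)-2-(3-methylbut-2-en-1-yl)benzaldehyde | O=Cc1cc(OCOC)c(O)cc1CC=C(C)C
F13 | step 3 | 5-(methoxymethoxy)-4-[(2-methylbut-3-yn-2-yl)oxy]-2-(3-methylbut-2-en-1-yl)benzaldehyde | O=Cc1cc(OCOC)c(OC(C)(C)C#C)cc1CC=C(C)C
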